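The leftover I wanted from each flask was target, dissolved and crystalline counted together, at the end of the run.

    crystals ⇌ target, rate k1*(cs1 - [target]) while solid is left; crystals form when [target] > cs1 (cs1 = 6.3 mM, k1 = 1.1 s⁻¹)
    substrate → target, rate k2*[substrate]/(1 + ([substrate]/sat2)) (sat2 = 0.15 mM, k2 = 3.0 s⁻¹, Ea2 = 62.0 kJ mol⁻¹)
    target → over-reaction product (k3 = 0.0061 s⁻¹, Ea3 = 64.0 kJ mol⁻¹)
    (constants at −20 °C)

all flasks: substrate 18 mM; time 2.5 min

| run | temperature | remark |
|---|---|---|
| noon | −40 °C |  |
| winter | −20 °C |  |
| summer |  | at −20 °C until 50 s, from then on at −40 °C |

- for target the crystals are counted in
- as a solid, counted per litre of solution: crystals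
- the list of constants is for −20 °C, to be carried to other temperatures by the activation energies

1. the flask that comes out highest in amount of target, in percent of the substrate charged, or "all alike" when all lie within 1.5 percentage points (noon / winter / summer / all alike)
2. target at the end, in percent of the substrate charged, noon
3. target at the end, in percent of the substrate charged, winter
4. target at the end, in percent of the substrate charged, summer

Two rates carried my reckoning, both taken at −20 °C. M, the making rate, was the rate constant of the substrate step times its sat, 0.450 mM s⁻¹, since the charge of 18 mM lay far above sat 0.15 mM. D, the drain, was 0.0384 mM s⁻¹: the zero-order rate of over-reaction from dissolved target held at the solubility 6.3 mM while crystals stand. M was 11.7 times D, so I neglected the drain during the rise and reckoned that in winter dissolved target reached the solubility after ts = 14.0 s and the substrate lasted about 40.0 s.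

I charged the drain from half of ts onward. By this reckoning winter lost 30.5% of the charge, leaving 69.5%, and it still held more target than the solubility. Summer ran alike until 50 s, later than the 40.0 s of making. After that, cooling divided D by 14, so I reckoned that summer lost 10.8% and kept 89.2%. At noon cooling divided M by 13, so I reckoned 5.39 mM made, less than the solubility. I therefore expected no crystals in the noon flask, and a yield of 29.9% of the charge.

The forecast gave 28.7% for noon, 69.2% for winter and 88.9% for summer, and it named summer highest, holding that “Over-reaction then drains the solution steadily at about the solubility level”. My noon figure, counted before any over-reaction, was higher than its figure.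

The simulation gave 28.7% at noon, 69.3% in winter and 89.0% in summer, with summer highest. In winter, target fell from 85.3% at 1.25 min to 69.3% at 2.50 min, with crystals still at 34.5%, a drop of 16 percentage points, and D over that interval gives 16 points. In summer, target fell from 89.0% at 2.50 min to 67.8% at 25.0 min, with crystals still at 32.8%, a drop of 21 points against 21 points from the cold drain.

The rate constants come from no measurement; the result is computed.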